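## Structural features

The target is a C15 dibromide with three rings. Ring A is a cyclohexane (C5a, C6, C7, C8, C9, C9a in 1-benzoxepine numbering), ring B an oxepane (O1, C2, C3, C4, C5, C5a, C9a) fused to it across C5a–C9a, and ring C an oxirane on C3–C4. The ring fusion is trans: C9a–O1 and C5a–C5 are both equatorial on the ring A chair, and the angular methyl on C9a is axial, anti to H-5a and syn-axial to one methyl of the C6 gem-dimethyl group. C7 carries an equatorial bromine, 1,3-cis to the C5 branch across the quaternary C6. The epoxide oxygen on C3 (quaternary, methyl-bearing) and C4 lies on the face of H-5a. C2 is an enol ether carbon with an exocyclic bromomethylidene of E geometry, so the bromine sits on the crowded side, syn to C3. The fragile parts are the bromo enol ether next to the epoxide (acid, Lewis acids, zerovalent metals) and the neopentyl secondary bromide (elimination towards C8, methyl shift on ionisation). The real difficulties are the C9a–C5a–C6 array with a ring-fusion CH between two fully substituted carbons, closure of a seven-membered ring at a tertiary oxygen, and the contra-steric E-bromomethylidene. A further one is that the C7 oxygen used for stereocontrol must be replaced by bromine with net retention, because the carbinol carbon of the enone has the same spatial sense as C7–Br in the target. The key step exploits the position of the C6 gem-dimethyl carbon between the heteroatom-bearing C7 and the ring-fusion C5a that carries the C5 methylene: this is the retron of conjugate methylation of a 3-methyl-4-oxycyclohex-2-enone followed by alkylation of the enolate.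

## Logic of the disconnections

25 to 24. One vinylic C–H of 25 is traced back to a C–Br bond. The E isomer has bromine on the hindered side, which sterically governed bromination–elimination would not favour. In 24 the geometry question becomes a choice between two C–Br bonds, and the more exposed one (syn to O1) is the one to be removed. The forward step must leave the ring A bromide and the allylic epoxide untouched.

24 to 23. The exocyclic C=C bond is cut back to a lactone carbonyl. This keeps the acid-labile enol ether out of the route until the last two steps and lets ring B be made by acyl chemistry. The demand is a carbonyl olefination of a shielded lactone without α-hydrogen, under conditions that spare the epoxide.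

23 to 22. Both C–O bonds of ring C are cut. In 22 the ring alkene is the only alkene, so chemoselectivity is not an issue and two stereocentres are removed at once. The oxidant must be electrophilic enough for an enoate-type alkene and must attack anti to the axial angular methyl.

22 to 21, 20, 19 and 18. The C7–Br bond is cut with inversion to an axial C7–OH in 21, which is traced through ketone 20 and the equatorial alcohol 19 to the silyl ether 18. The equatorial oxygen is what the stereochemical relay of the key step produces, so a single displacement would give the wrong epimer; the oxidation–reduction pair corrects this. Keeping bromine out until this point protects it from hydride, tin and palladium reagents. The demands are equatorial hydride delivery and an SN2 displacement at a neopentyl carbon.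

18 to 17, 16 and 15. The acyl C2–O1 bond and the C2–C3 bond are cut (C2 comes from CO), then C3–I and C3–Sn back to the alkyne of 15. The but-2-ynyl chain of 15 already holds C5, C4, C3 and the C3 methyl, so ring B reduces to a side chain on a monocyclic alcohol. The forward steps need anti hydrometalation with the metal on the methyl-bearing carbon, and capture of an acylpalladium by a tertiary hydroxyl in a seven-membered closure.

15 to 14, 13 and 12. At C9a the methyl C–H bond (hydride opening), the spiro-epoxide C–O bonds and the C=CH2 bond are cut back to the ketone of 12. Direct methyl addition to 12 would come from the equatorial side and give the wrong carbinol; the three-step detour delivers oxygen equatorially instead. The demands are a non-basic methylenation that does not epimerise the α-centre, and equatorial epoxidation.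

12 to 6, 7 and 8 (through 11, 10 and 9). This is the key cut: the second C6–CH3 bond and the C5a–C5 bond. It removes a quaternary carbon and the whole ring B chain in one operation and leaves a simple enone with one stereocentre. The forward step must keep the enolate regiochemistry fixed until it is alkylated, and the C7 oxygen must relay its configuration to C5a.

6 to 5, 4, 3, 2 and 1. The ketone is masked as a dioxolane (which transposes the enone), the vinylic C–CH3 bond is cut to a C–I bond, then O–Si, the carbinol C–H and the C–I bond. Iodine serves first as the large group in the asymmetric reduction and then as the handle for the methyl group, and the sequence ends at a commercial achiral enone. The demands are catalyst-controlled facial selectivity and a mild ketal hydrolysis that spares the allylic silyl ether.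

## Other disconnections considered

Alternative 1: The C2–C3 bond of ring B is cut. In the forward direction SnBr4 ionises the α-acetoxy ether A1, a mixed acetal at the tertiary oxygen carrying a CHBr2 group and a (Z)-vinylsilane side chain. The silyl-bearing carbon attacks the oxocarbenium ion at its ipso position and loss of silicon gives the dibromomethyl oxepene A2.
- In its favour: the exocyclic carbon arrives with both bromines, so the enol ether arises by loss of HBr and the olefination of a hindered lactone (steps 18 and 19) is avoided. On this point it is better than the chosen plan.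
- Equal: ring A with its three stereocentres would be the same, and the vinylsilane would come from the alkyne of 15 by the same anti-hydrometalation logic.
- Against: A1 needs a mixed acetal between a hindered tertiary alcohol and a dibromoacetaldehyde equivalent; the oxocarbenium ion is destabilised by two α-bromines; the ring A bromide and the tertiary ether meet a strong Lewis acid. Elimination from A2 offers no handle on the bromomethylidene geometry, and the epoxide would then have to be introduced beside an electron-rich enol ether.
- Mechanistically it is a cationic seven-membered closure, against an acylpalladium capture here. Step economy is roughly equal.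

Alternative 2: The C3–C4 bond and the C4–O bond of ring C are cut together. In the forward direction SmI2 reduces one C–Br bond of the 2,2-dibromopropanoate aldehyde A3, the bromo enolate adds to the aldehyde (closing ring B) and the alkoxide displaces the second bromide (closing ring C). The product A4 is identical with 23.
- In its favour: rings B and C and both their stereocentres form in one step, replacing steps 10, 11, 12 and 17, with no tin and no CO. In step economy it is clearly better.
- Equal: it ends at the same lactone and so faces the same final two steps, and it needs the same ring A carbinol array.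
- Against: SmI2 must discriminate between three kinds of C–Br bond. The aldol step sets C3 and C4 relative to ring A without an obvious controlling element, and only the adduct with oxygen and bromine anti can close. The tertiary alcohol must be acylated by a hindered dibromoacyl halide before the aldehyde is unveiled, since the free hydroxy aldehyde would form a five-membered lactol.
- It concentrates the stereochemical risk in one reductive step, whereas the chosen plan relies on substrate-controlled epoxidation of a rigid bicyclic lactone.

Alternative 3: The retron is an electrocyclic ring opening. The bond between the lactone α-carbon (C3) and C5a, absent from the target, is re-formed to give the cyclobutene-fused γ-lactone A6, the [2+2] photoadduct of butenolide A5 and acetylene. Heating A6 would give the dienyl lactone A7.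
- In its favour: a two-carbon ring expansion of an easily made butenolide with no hydrometalation or carbonylation. Up to A7 it is equal or better in step count.
- Against: opening a cis-fused bicyclo[3.2.0]heptene to a cis,cis-diene must be disrotatory, which the Woodward–Hoffmann rules forbid for a thermal four-electron process; the allowed conrotatory mode would put a trans double bond in the seven-membered ring. The forcing conditions are unlikely to spare the neopentyl bromide. The photocycloaddition must create two adjacent quaternary carbons and irradiates a C–Br bond.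
- A7 has lost the C5a stereocentre that the chosen key step sets. It would have to be regained by a site- and face-selective reduction of the γ,δ-alkene before the route could join the chosen one at 22.

Key step: step 6

Assumption: 1 is taken as purchased, and the sense of the oxazaborolidine reduction follows the usual large/small model with the iodoalkene arm of 2 as the large group.

## Route

Step 1
Reactants: 1 1,4-dioxaspiro[4.5]dec-6-en-8-one
Product: 2 7-iodo-1,4-dioxaspiro[4.5]dec-6-en-8-one
Conditions: I2, K2CO3, DMAP (cat.), THF/H2O, 23 °C
Reagents that add atoms: iodine, [I][I]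
Why: α-Iodination of a cyclic enone by amine conjugate addition, iodination of the enolate and elimination (Baylis–Hillman-type addition–elimination); the ketal is stable to the basic medium.

Step 2
Reactants: 2 7-iodo-1,4-dioxaspiro[4.5]dec-6-en-8-one
Product: 3 (8R)-7-iodo-1,4-dioxaspiro[4.5]dec-6-en-8-ol
Conditions: (S)-2-methyl-CBS-oxazaborolidine (10 mol%), BH3·SMe2, THF, −20 °C; MeOH
Reagents that add atoms: none
Why: Corey–Bakshi–Shibata reduction; the iodoalkene arm acts as the large substituent, so the (S)-catalyst should deliver hydride to the face that gives the R carbinol.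

Step 3
Reactants: 3 (8R)-7-iodo-1,4-dioxaspiro[4.5]dec-6-en-8-ol
Product: 4 tert-butyl{[(8R)-7-iodo-1,4-dioxaspiro[4.5]dec-6-en-8-yl]oxy}dimethylsilane
Conditions: TBSCl, imidazole, DMF, 23 °C
Reagents that add atoms: tert-butyldimethylsilyl chloride, CC(C)(C)[Si](C)(C)Cl
Why: Standard silylation of a secondary allylic alcohol; a silyl ether, unlike an ester, is not expelled from the γ-position in the later cuprate step.

Step 4
Reactants: 4 tert-butyl{[(8R)-7-iodo-1,4-dioxaspiro[4.5]dec-6-en-8-yl]oxy}dimethylsilane
Product: 5 tert-butyldimethyl{[(8R)-7-methyl-1,4-dioxaspiro[4.5]dec-6-en-8-yl]oxy}silane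
Conditions: MeZnCl, Pd(dppf)Cl2 (5 mol%), THF, 50 °C
Reagents that add atoms: methylzinc chloride, C[Zn]Cl
Why: Negishi coupling of an alkenyl iodide (oxidative addition, transmetalation, reductive elimination); the stereocentre is not involved and the ketal and silyl ether are inert.

Step 5
Reactants: 5 tert-butyldimethyl{[(8R)-7-methyl-1,4-dioxaspiro[4.5]dec-6-en-8-yl]oxy}silane
Product: 6 (4R)-4-[(tert-butyldimethylsilyl)oxy]-3-methylcyclohex-2-en-1-one
Conditions: PPTS (cat.), acetone/H2O (10:1), 45 °C
Reagents that add atoms: water, O
Why: Acid-catalysed hydrolysis of an allylic ketal, which ionises readily and so allows conditions mild enough for the secondary silyl ether; the carbonyl emerges conjugated with the methyl-bearing alkene.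

Step 6
Reactants: 6 (4R)-4-[(tert-butyldimethylsilyl)oxy]-3-methylcyclohex-2-en-1-one; 7 methyllithium; 8 1-bromobut-2-yne
Product: 12 (2R,4R)-2-(but-2-yn-1-yl)-4-[(tert-butyldimethylsilyl)oxy]-3,3-dimethylcyclohexan-1-one, via lithium dimethylcuprate 9 (not isolated), via lithium enolate 10 (not isolated), via trans ketone 11 (not isolated)
Conditions: CuI, Et2O, 0 °C (7 gives 9); 6, −20 → 0 °C; then THF, DMPU, 8, −40 → 0 °C; then MeOH, NaOMe, 23 °C; aq NH4Cl/NH3
Reagents that add atoms: none
Why: Cuprate 9 adds to the enone through a copper–alkene π-complex and a formally trivalent β-cuprio enolate, whose reductive elimination forms the C3–CH3 bond and leaves lithium enolate 10 with its double bond fixed between C1 and C2. In the aprotic medium this enolate cannot move to the C6 side, and DMPU frees it from the MeCu aggregate so that the SN2-reactive propargylic bromide 8 forms the C2–CH2 bond; the closest known reaction type is the tandem organocuprate conjugate addition–enolate alkylation of 3-alkylcyclohexenones. No ring is closed. C3 becomes a gem-dimethyl carbon without chirality, so the face of methyl delivery does not matter, and the silyloxy group on C4 is γ to the enolate carbon and cannot be expelled. Kinetically the electrophile should enter axially, anti to the pseudoaxial C3 methyl and to the C4 substituent, giving mainly the trans epimer 11. The only new stereocentre, C2, is α to the ketone: methoxide equilibrates it while the non-enolisable C4 centre stays fixed, and the C4 silyloxy group is the controlling element because only in 12 are both substituents equatorial. The selectivities needed are C2 over C6 alkylation, mono- over polyalkylation and cis over trans; the first two rest on the regiodefined enolate, the low temperature and the single hydrogen left at the neopentyl C2, the third on thermodynamics, with residual 11 separated and re-equilibrated.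

Step 7
Reactants: 12 (2R,4R)-2-(but-2-yn-1-yl)-4-[(tert-butyldimethylsilyl)oxy]-3,3-dimethylcyclohexan-1-one
Product: 13 tert-butyl{[(1R,3S)-3-(but-2-yn-1-yl)-2,2-dimethyl-4-methylidenecyclohexyl]oxy}dimethylsilane
Conditions: Zn, CH2Br2, TiCl4, THF/CH2Cl2, 0 → 23 °C
Reagents that add atoms: dibromomethane, BrCBr
Why: Takai–Lombardo methylenation; the non-basic gem-dimetallic reagent converts hindered, enolisable ketones to methylene compounds without epimerising the α-centre, and leaves the alkyne and the silyl ether alone.

Step 8
Reactants: 13 tert-butyl{[(1R,3S)-3-(but-2-yn-1-yl)-2,2-dimethyl-4-methylidenecyclohexyl]oxy}dimethylsilane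
Product: 14 tert-butyl{[(3R,4R,6R)-4-(but-2-yn-1-yl)-5,5-dimethyl-1-oxaspiro[2.5]octan-6-yl]oxy}dimethylsilane
Conditions: mCPBA, NaHCO3, CH2Cl2, 0 °C
Reagents that add atoms: 3-chloroperoxybenzoic acid, OOC(=O)c1cccc(Cl)c1
Why: Prilezhaev epoxidation of the 1,1-disubstituted alkene, which reacts far faster than the internal alkyne. The chair is locked with both ring substituents equatorial, and the axial methyl of the gem-dimethyl carbon blocks the axial trajectory, so the peracid should approach equatorially and place oxygen equatorial, trans to the butynyl chain.

Step 9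
Reactants: 14 tert-butyl{[(3R,4R,6R)-4-(but-2-yn-1-yl)-5,5-dimethyl-1-oxaspiro[2.5]octan-6-yl]oxy}dimethylsilane
Product: 15 (1R,2R,4R)-2-(but-2-yn-1-yl)-4-[(tert-butyldimethylsilyl)oxy]-1,3,3-trimethylcyclohexan-1-ol
Conditions: LiAlH4, THF, 0 → 40 °C
Reagents that add atoms: none
Why: SN2 hydride opening at the unsubstituted epoxide carbon turns the axial CH2 into the axial methyl and leaves the equatorial tertiary alcohol; the isolated alkyne and the silyl ether are not reduced under these conditions.

Step 10
Reactants: 15 (1R,2R,4R)-2-(but-2-yn-1-yl)-4-[(tert-butyldimethylsilyl)oxy]-1,3,3-trimethylcyclohexan-1-ol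
Product: 16 (1R,2R,4R)-4-[(tert-butyldimethylsilyl)oxy]-1,3,3-trimethyl-2-[(2Z)-3-(tributylstannyl)but-2-en-1-yl]cyclohexan-1-ol
Conditions: Bu3SnH (slow addition), [Cp*Ru(MeCN)3]PF6 (3 mol%), CH2Cl2, 23 °C
Reagents that add atoms: tributyltin hydride, CCCC[SnH](CCCC)CCCC
Why: Ruthenium-catalysed trans-hydrostannation adds H and Sn anti across the alkyne and gives the Z-alkenylstannane. The chloride-free cationic catalyst offers no hydrogen-bond steering by the remote hydroxyl, so tin should go to the less hindered, methyl-bearing carbon, distal to the branched ring.

Step 11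
Reactants: 16 (1R,2R,4R)-4-[(tert-butyldimethylsilyl)oxy]-1,3,3-trimethyl-2-[(2Z)-3-(tributylstannyl)but-2-en-1-yl]cyclohexan-1-ol
Product: 17 (1R,2R,4R)-4-[(tert-butyldimethylsilyl)oxy]-2-[(2Z)-3-iodobut-2-en-1-yl]-1,3,3-trimethylcyclohexan-1-ol
Conditions: I2, CH2Cl2, 0 °C
Reagents that add atoms: iodine, [I][I]
Why: Iododestannylation replaces tin by iodine at the same carbon with retention of alkene geometry; the alkenylstannane is much more reactive towards iodine than any other group present.

Step 12
Reactants: 17 (1R,2R,4R)-4-[(tert-butyldimethylsilyl)oxy]-2-[(2Z)-3-iodobut-2-en-1-yl]-1,3,3-trimethylcyclohexan-1-ol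
Product: 18 (5aR,7R,9aR)-7-[(tert-butyldimethylsilyl)oxy]-3,6,6,9a-tetramethyl-5a,6,7,8,9,9a-hexahydro-1-benzoxepin-2(5H)-one
Conditions: Pd(PPh3)4 (10 mol%), CO (3 bar), K2CO3, DMF, 70 °C
Reagents that add atoms: carbon monoxide, [C-]#[O+]
Why: Palladium-catalysed carbonylative lactonisation: zerovalent palladium inserts into the C–I bond, CO inserts, and the acylpalladium is captured by the tertiary hydroxyl. The Z geometry holds the acyl group and the hydroxyl on the same side, and the substituents flanking the carbinol favour the seven-membered closure.

Step 13
Reactants: 18 (5aR,7R,9aR)-7-[(tert-butyldimethylsilyl)oxy]-3,6,6,9a-tetramethyl-5a,6,7,8,9,9a-hexahydro-1-benzoxepin-2(5H)-one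
Product: 19 (5aR,7R,9aR)-7-hydroxy-3,6,6,9a-tetramethyl-5a,6,7,8,9,9a-hexahydro-1-benzoxepin-2(5H)-one
Conditions: HF (48% aq), MeCN, 23 °C
Reagents that add atoms: none
Why: Acidic fluoride cleaves the hindered secondary silyl ether; the unsaturated lactone is stable to these conditions.

Step 14
Reactants: 19 (5aR,7R,9aR)-7-hydroxy-3,6,6,9a-tetramethyl-5a,6,7,8,9,9a-hexahydro-1-benzoxepin-2(5H)-one
Product: 20 (5aR,9aR)-3,6,6,9a-tetramethyl-5a,8,9,9a-tetrahydro-1-benzoxepine-2,7(5H,6H)-dione
Conditions: Dess–Martin periodinane, NaHCO3, CH2Cl2, 23 °C
Reagents that add atoms: none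
Why: Dess–Martin oxidation of the secondary alcohol; the new ketone lies between a quaternary carbon and a CH2, so no stereocentre is at risk.

Step 15
Reactants: 20 (5aR,9aR)-3,6,6,9a-tetramethyl-5a,8,9,9a-tetrahydro-1-benzoxepine-2,7(5H,6H)-dione
Product: 21 (5aR,7S,9aR)-7-hydroxy-3,6,6,9a-tetramethyl-5a,6,7,8,9,9a-hexahydro-1-benzoxepin-2(5H)-one
Conditions: LiBH(s-Bu)3, THF, −78 °C; aq NH4Cl
Reagents that add atoms: none
Why: The bulky trialkylborohydride should attack the ketone from the equatorial direction and give the axial alcohol, as with 2,2-dimethylcyclohexanones in general; at −78 °C the ketone reacts much faster than the shielded conjugated lactone.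

Step 16
Reactants: 21 (5aR,7S,9aR)-7-hydroxy-3,6,6,9a-tetramethyl-5a,6,7,8,9,9a-hexahydro-1-benzoxepin-2(5H)-one
Product: 22 (5aR,7R,9aR)-7-bromo-3,6,6,9a-tetramethyl-5a,6,7,8,9,9a-hexahydro-1-benzoxepin-2(5H)-one
Conditions: CBr4, P(n-Oct)3, toluene, 70 °C
Reagents that add atoms: carbon tetrabromide, BrC(Br)(Br)Br
Why: Appel reaction: bromide displaces the axial alkoxyphosphonium group along the open equatorial trajectory with inversion, giving the equatorial bromide. The trialkylphosphine variant at elevated temperature is the known remedy for neopentyl secondary alcohols, and weakly basic bromide should substitute faster than it eliminates towards C8.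

Step 17
Reactants: 22 (5aR,7R,9aR)-7-bromo-3,6,6,9a-tetramethyl-5a,6,7,8,9,9a-hexahydro-1-benzoxepin-2(5H)-one
Product: 23 (3S,4S,5aR,7R,9aR)-7-bromo-3,4-epoxy-3,6,6,9a-tetramethyloctahydro-1-benzoxepin-2(3H)-one
Conditions: KHSO5 (as 2KHSO5·KHSO4·K2SO4), CF3COCH3, NaHCO3, aq Na2EDTA, MeCN, 0 °C
Reagents that add atoms: potassium peroxymonosulfate, [K+].OOS(=O)(=O)[O-]
Why: Methyl(trifluoromethyl)dioxirane made in situ is electrophilic enough for an α-methyl unsaturated lactone and transfers oxygen in a concerted way. The face anti to the axial angular methyl and the axial C6 methyl (the face of H-5a) is the open one, so C3 and C4 should be set together with oxygen on that face.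

Step 18
Reactants: 23 (3S,4S,5aR,7R,9aR)-7-bromo-3,4-epoxy-3,6,6,9a-tetramethyloctahydro-1-benzoxepin-2(3H)-one
Product: 24 (3S,4S,5aR,7R,9aR)-7-bromo-2-(dibromomethylidene)-3,4-epoxy-3,6,6,9a-tetramethyldecahydro-1-benzoxepine
Conditions: [Ph3PCHBr2]Br, KOtBu, toluene, 23 °C; then 23, 90 °C
Reagents that add atoms: (dibromomethyl)triphenylphosphonium bromide, BrC(Br)[P+](c1ccccc1)(c1ccccc1)c1ccccc1.[Br-]
Why: Wittig-type dibromomethylenation of a lactone carbonyl by Ph3P=CBr2 (Ramirez olefination); the ylide is made from the preformed salt so that no Ph3PBr2 is present to open the epoxide. The lactone has no α-hydrogen, so enolisation cannot compete.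

Step 19
Reactants: 24 (3S,4S,5aR,7R,9aR)-7-bromo-2-(dibromomethylidene)-3,4-epoxy-3,6,6,9a-tetramethyldecahydro-1-benzoxepine
Product: 25 (2E,3S,4S,5aR,7R,9aR)-7-bromo-2-(bromomethylidene)-3,4-epoxy-3,6,6,9a-tetramethyldecahydro-1-benzoxepine
Conditions: Pd(PPh3)4 (5 mol%), Bu3SnH (1.05 equiv, slow addition), toluene, 23 °C, dark
Reagents that add atoms: none
Why: Palladium-catalysed hydrogenolysis of a 1,1-dibromoalkene: zerovalent palladium should insert into the less hindered C–Br bond (syn to O1, remote from quaternary C3), and the tin hydride replaces it by hydrogen with retention, leaving bromine syn to C3, which is the E isomer. The remaining vinylic bromide reacts much more slowly, and the alkyl bromide does not add to zerovalent palladium under these conditions.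

## Compound list

1 | 1,4-dioxaspiro[4.5]dec-6-en-8-one | O=C1C=CC2(CC1)OCCO2 | starting material
2 | 7-iodo-1,4-dioxaspiro[4.5]dec-6-en-8-one | O=C1CCC2(OCCO2)C=C1I | intermediate
3 | (8R)-7-iodo-1,4-dioxaspiro[4.5]dec-6-en-8-ol | IC1=CC2(CC[C@H]1O)OCCO2 | intermediate
4 | tert-butyl{[(8R)-7-iodo-1,4-dioxaspiro[4.5]dec-6-en-8-yl]oxy}dimethylsilane | IC1=CC2(CC[C@H]1O[Si](C)(C)C(C)(C)C)OCCO2 | intermediate
5 | tert-butyldimethyl{[(8R)-7-methyl-1,4-dioxaspiro[4.5]dec-6-en-8-yl]oxy}silane | CC1=CC2(CC[C@H]1O[Si](C)(C)C(C)(C)C)OCCO2 | intermediate
6 | (4R)-4-[(tert-butyldimethylsilyl)oxy]-3-methylcyclohex-2-en-1-one | CC1=CC(=O)CC[C@H]1O[Si](C)(C)C(C)(C)C | intermediate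
7 | methyllithium | [Li]C | starting material
8 | 1-bromobut-2-yne | CC#CCBr | starting material
9 | lithium dimethylcuprate | [Li+].C[Cu-]C | intermediate
10 | lithium (4R)-4-[(tert-butyldimethylsilyl)oxy]-3,3-dimethylcyclohex-1-en-1-olate | CC1(C)[C@H](O[Si](C)(C)C(C)(C)C)CCC([O-])=C1.[Li+] | intermediate
11 | (2S,4R)-2-(but-2-yn-1-yl)-4-[(tert-butyldimethylsilyl)oxy]-3,3-dimethylcyclohexan-1-one (trans epimer) | CC1(C)[C@H](O[Si](C)(C)C(C)(C)C)CCC(=O)[C@H]1CC#CC | intermediate
12 | (2R,4R)-2-(but-2-yn-1-yl)-4-[(tert-butyldimethylsilyl)oxy]-3,3-dimethylcyclohexan-1-one (cis epimer) | CC1(C)[C@H](O[Si](C)(C)C(C)(C)C)CCC(=O)[C@@H]1CC#CC | intermediate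
13 | tert-butyl{[(1R,3S)-3-(but-2-yn-1-yl)-2,2-dimethyl-4-methylidenecyclohexyl]oxy}dimethylsilane | CC1(C)[C@H](O[Si](C)(C)C(C)(C)C)CCC(=C)[C@@H]1CC#CC | intermediate
14 | tert-butyl{[(3R,4R,6R)-4-(but-2-yn-1-yl)-5,5-dimethyl-1-oxaspiro[2.5]octan-6-yl]oxy}dimethylsilane | CC1(C)[C@H](O[Si](C)(C)C(C)(C)C)CC[C@]2(CO2)[C@@H]1CC#CC | intermediate
15 | (1R,2R,4R)-2-(but-2-yn-1-yl)-4-[(tert-butyldimethylsilyl)oxy]-1,3,3-trimethylcyclohexan-1-ol | CC1(C)[C@H](O[Si](C)(C)C(C)(C)C)CC[C@@](C)(O)[C@@H]1CC#CC | intermediate
16 | (1R,2R,4R)-4-[(tert-butyldimethylsilyl)oxy]-1,3,3-trimethyl-2-[(2Z)-3-(tributylstannyl)but-2-en-1-yl]cyclohexan-1-ol | CC1(C)[C@H](O[Si](C)(C)C(C)(C)C)CC[C@@](C)(O)[C@@H]1C/C=C(/C)[Sn](CCCC)(CCCC)CCCC | intermediate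
17 | (1R,2R,4R)-4-[(tert-butyldimethylsilyl)oxy]-2-[(2Z)-3-iodobut-2-en-1-yl]-1,3,3-trimethylcyclohexan-1-ol | CC1(C)[C@H](O[Si](C)(C)C(C)(C)C)CC[C@@](C)(O)[C@@H]1C/C=C(/C)I | intermediate
18 | (5aR,7R,9aR)-7-[(tert-butyldimethylsilyl)oxy]-3,6,6,9a-tetramethyl-5a,6,7,8,9,9a-hexahydro-1-benzoxepin-2(5H)-one | CC1(C)[C@H](O[Si](C)(C)C(C)(C)C)CC[C@@]2(C)OC(=O)C(C)=CC[C@H]12 | intermediate
19 | (5aR,7R,9aR)-7-hydroxy-3,6,6,9a-tetramethyl-5a,6,7,8,9,9a-hexahydro-1-benzoxepin-2(5H)-one | CC1(C)[C@H](O)CC[C@@]2(C)OC(=O)C(C)=CC[C@H]12 | intermediate
20 | (5aR,9aR)-3,6,6,9a-tetramethyl-5a,8,9,9a-tetrahydro-1-benzoxepine-2,7(5H,6H)-dione | CC1(C)C(=O)CC[C@@]2(C)OC(=O)C(C)=CC[C@H]12 | intermediate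
21 | (5aR,7S,9aR)-7-hydroxy-3,6,6,9a-tetramethyl-5a,6,7,8,9,9a-hexahydro-1-benzoxepin-2(5H)-one (axial alcohol) | CC1(C)[C@@H](O)CC[C@@]2(C)OC(=O)C(C)=CC[C@H]12 | intermediate
22 | (5aR,7R,9aR)-7-bromo-3,6,6,9a-tetramethyl-5a,6,7,8,9,9a-hexahydro-1-benzoxepin-2(5H)-one | CC1(C)[C@H](Br)CC[C@@]2(C)OC(=O)C(C)=CC[C@H]12 | intermediate
23 | (3S,4S,5aR,7R,9aR)-7-bromo-3,4-epoxy-3,6,6,9a-tetramethyloctahydro-1-benzoxepin-2(3H)-one | CC1(C)[C@H](Br)CC[C@@]2(C)OC(=O)[C@@]3(C)O[C@H]3C[C@H]12 | intermediate
24 | (3S,4S,5aR,7R,9aR)-7-bromo-2-(dibromomethylidene)-3,4-epoxy-3,6,6,9a-tetramethyldecahydro-1-benzoxepine | CC1(C)[C@H](Br)CC[C@@]2(C)OC(=C(Br)Br)[C@@]3(C)O[C@H]3C[C@H]12 | intermediate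
25 | (2E,3S,4S,5aR,7R,9aR)-7-bromo-2-(bromomethylidene)-3,4-epoxy-3,6,6,9a-tetramethyldecahydro-1-benzoxepine | CC1(C)[C@H](Br)CC[C@@]2(C)O/C(=C/Br)[C@@]3(C)O[C@H]3C[C@H]12 | target

## Step count and least certain steps

Total step count: 19. Longest linear sequence: 19 steps from 1 (7 and 8 are purchased reagents).

Step 6 (key step). The most likely failure is slow alkylation of the copper-bound enolate at a carbon next to a quaternary centre. Proton transfer would then scramble the enolate and lead to alkylation at C6 or dialkylation. A second weakness is that the equatorial groups of 12 are each gauche to both geminal methyls, so the energy gap to 11 may be small and the equilibration may stop at a mixture that needs recycling. The fallback sets out from 6. Me2CuLi in the presence of Me3SiCl would give the trimethylsilyl enol ether F1, which is isolated. MeLi in THF then releases a copper-free lithium enolate of the same regiochemistry, which is alkylated with 8 and equilibrated with NaOMe as before, returning to the route at 12.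

Step 18. The ylide may fail to add to a lactone carbonyl shielded by the quaternary epoxide carbon and the tertiary alkoxy group, and the heating needed may open the epoxide. The fallback sets out from 23. Petasis methylenation (Cp2TiMe2, toluene, 70 °C) would give the methylidene enol ether F2. Two cycles of bromine addition (Br2, CH2Cl2, −78 °C) and dehydrobromination (DBU), run without isolating the monobromide, would then give 24, where the route is rejoined.

Step 19. Palladium may discriminate poorly between the two vinylic C–Br bonds or reduce both. Tin radicals could remove the ring A bromine, and zerovalent palladium could ionise the allylic epoxide. The fallback sets out from 23 and passes through the methylidene enol ether F2 described above. A single bromine addition–dehydrobromination would give 25 together with the (Z)-bromomethylidene isomer F3, probably with F3 predominating because the geometry is then not directed. The isomers would be separated and F3 re-equilibrated by bromine-atom catalysis and recycled, so the route is rejoined at 25.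

Step 12. Capture of the acylpalladium by a hindered tertiary hydroxyl in a seven-membered closure may be too slow, so that reduction or intermolecular acylation takes over. The fallback sets out from 15 and closes the ring by metathesis. Semihydrogenation (H2, Pd/CaCO3 poisoned with Pb(OAc)2, quinoline) would give the (Z)-butenyl alcohol F4. Deprotonation with n-BuLi and acylation with methacryloyl chloride would give the methacrylate F5. Ring-closing metathesis with the second-generation Hoveyda–Grubbs catalyst in toluene at 80 °C would release propene and return to the route at 18.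

Step 10. Without a directing effect the regioselectivity of tin delivery rests on sterics alone and may be insufficient. The fallback sets out from 15 and tethers the metalloid. Silylation with (HMe2Si)2NH would give the dimethylsilyl ether F6. The same ruthenium catalyst should then effect an intramolecular endo-dig trans-hydrosilylation to the seven-membered alkenylsiloxane F7, with silicon necessarily on the methyl-bearing carbon. Iododesilylation with N-iodosuccinimide in (CF3)2CHOH, then K2CO3 in MeOH to free the tertiary alcohol, rejoins the route at 17.

Step 17. The dioxirane may attack the face syn to the angular methyl. The fallback sets out from 22 and turns the same facial preference to the opposite result. N-Bromosuccinimide in aqueous acetone would place bromine on C3 from the face the electrophile prefers and water on C4 from the other face, giving the bromohydrin F8. K2CO3 then closes the epoxide by displacement at C3, so the oxygen ends on the face opposite to the initial attack, returning to the route at 23.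

## Further compounds

F1 | step 6 | tert-butyl{[(1R)-2,2-dimethyl-4-[(trimethylsilyl)oxy]cyclohex-3-en-1-yl]oxy}dimethylsilane | CC1(C)[C@H](O[Si](C)(C)C(C)(C)C)CCC(O[Si](C)(C)C)=C1
F2 | step 18 | (3S,4S,5aR,7R,9aR)-7-bromo-3,4-epoxy-3,6,6,9a-tetramethyl-2-methylidenedecahydro-1-benzoxepine | CC1(C)[C@H](Br)CC[C@@]2(C)OC(=C)[C@@]3(C)O[C@H]3C[C@H]12
F3 | step 19 | (2Z)-isomer of 25 | CC1(C)[C@H](Br)CC[C@@]2(C)O/C(=C\Br)[C@@]3(C)O[C@H]3C[C@H]12
F4 | step 12 | (1R,2R,4R)-2-[(2Z)-but-2-en-1-yl]-4-[(tert-butyldimethylsilyl)oxy]-1,3,3-trimethylcyclohexan-1-ol | CC1(C)[C@H](O[Si](C)(C)C(C)(C)C)CC[C@@](C)(O)[C@@H]1C/C=C\C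
F5 | step 12 | methacrylate ester of F4 | CC1(C)[C@H](O[Si](C)(C)C(C)(C)C)CC[C@@](C)(OC(=O)C(C)=C)[C@@H]1C/C=C\C
F6 | step 10 | dimethylsilyl ether of 15 | CC1(C)[C@H](O[Si](C)(C)C(C)(C)C)CC[C@@](C)(O[SiH](C)C)[C@@H]1CC#CC
F7 | step 10 | seven-membered alkenylsiloxane (O–SiMe2 bridging the tertiary oxygen and the methyl-bearing alkene carbon) | CC1(C)[C@H](O[Si](C)(C)C(C)(C)C)CC[C@@]2(C)O[Si](C)(C)C(C)=CC[C@H]12
F8 | step 17 | bromohydrin of 22 (3-bromo anti to 4-hydroxy, hydroxyl on the face of H-5a) | CC1(C)[C@H](Br)CC[C@@]2(C)OC(=O)[C@](C)(Br)[C@@H](O)C[C@H]12
A1 | alternative 1 | α-acetoxy dibromoethyl ether of the ring A tertiary alcohol with (Z)-vinylsilane side chain | CC1(C)[C@H](Br)CC[C@@](C)(OC(OC(C)=O)C(Br)Br)[C@@H]1C/C=C(/C)[Si](C)(C)C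
A2 | alternative 1 | dibromomethyl oxepene | CC1(C)[C@H](Br)CC[C@@]2(C)O[C@@H](C(Br)Br)C(C)=CC[C@H]12
A3 | alternative 2 | 2,2-dibromopropanoate of the ring A tertiary alcohol with acetaldehyde side chain | CC1(C)[C@H](Br)CC[C@@](C)(OC(=O)C(C)(Br)Br)[C@@H]1CC=O
A4 | alternative 2 | tricyclic epoxy lactone (identical with 23) | CC1(C)[C@H](Br)CC[C@@]2(C)OC(=O)[C@@]3(C)O[C@H]3C[C@H]12
A5 | alternative 3 | bicyclic α-methyl butenolide | CC1(C)[C@H](Br)CC[C@@]2(C)OC(=O)C(C)=C12
A6 | alternative 3 | cyclobutene-fused γ-lactone (either cis-fused facial isomer) | CC1(C)[C@H](Br)CC[C@@]2(C)OC(=O)C3(C)C=CC123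
A7 | alternative 3 | bromo dienyl seven-membered lactone | CC1(C)[C@H](Br)CC[C@@]2(C)OC(=O)C(C)=CC=C12
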